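**Plan**
- The retrosynthesis first cuts the prenyl O–C bond at O7 and the C3–OH bond, leaving 7-hydroxy-3',4'-dimethoxyflavone.
- The chromone is then cut at C8a–O1, C4a–C4 and O1–C2. Ring A carries O1 (on C8a) and the C4 carbonyl carbon (on C4a) on adjacent carbons, which is the ortho-acylphenol pattern that an aryne generates when it inserts into the C–O bond of a carboxylic acid.
- This leads to 5-(benzyloxy)-3-bromobenzyne, released from a silyl triflate made in two steps from 4-(benzyloxy)phenol, and to 3-(3,4-dimethoxyphenyl)propiolic acid, made in one step from the aryl alkyne.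
- Forward: rings A and B are purchased. Ring C closes in the aryne step by 6-endo-dig attack of the new phenoxide on the ynone. Hydrogenolysis (benzyl and bromine together), 7-O-prenylation and C3 lithiation/borylation/oxidation follow.
- The target has no stereocentre and the prenyl alkene bears two identical methyl groups, so no stereochemistry has to be set.

Key step: step 4

Remark: of the two silyl triflates that can deliver this aryne, the one with the triflate next to bromine is used, because it derives from a mirror-symmetric dibromophenol and raises no regiochemical question.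

**Step 1**
Reactants: 1 4-(benzyloxy)phenol
Product: 2 4-(benzyloxy)-2,6-dibromophenol
Conditions: NBS (2.05 equiv), iPr2NH (10 mol %), CH2Cl2, 0 °C to rt
Reagents that add atoms: N-bromosuccinimide, O=C1CCC(=O)N1Br
Why: Electrophilic aromatic bromination, in which the free hydroxyl outranks the benzyl ether as director, its para position is blocked, and amine-activated NBS should brominate both ortho positions to give a symmetric dibromide.

**Step 2**
Reactants: 2 4-(benzyloxy)-2,6-dibromophenol
Product: 6 4-(benzyloxy)-2-bromo-6-(trimethylsilyl)phenyl trifluoromethanesulfonate, via trimethylsilyl ether 3 (not isolated), via aryllithium 4 (not isolated), via lithium phenoxide 5 (not isolated)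
Conditions: HMDS, THF, 70 °C, then evaporation; n-BuLi (1.05 equiv), THF, −100 to −80 °C; Tf2O, −100 to −80 °C
Reagents that add atoms: hexamethyldisilazane, C[Si](C)(C)N[Si](C)(C)C; trifluoromethanesulfonic anhydride, O=S(=O)(OS(=O)(=O)C(F)(F)F)C(F)(F)F; n-butyllithium, [Li]CCCC (supplies only the lithium of intermediates 4 and 5)
Why: O-silylation, bromine–lithium exchange at one of two equivalent bromines, retro-Brook 1,3-shift of silicon from oxygen to carbon and triflation of the phenoxide is the standard one-pot entry to ortho-silylaryl triflates, and the symmetry of 2 removes any choice of site.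

**Step 3**
Reactants: 7 4-ethynyl-1,2-dimethoxybenzene
Product: 9 3-(3,4-dimethoxyphenyl)prop-2-ynoic acid, via lithium acetylide 8 (not isolated)
Conditions: n-BuLi (1.05 equiv), THF, −78 °C; CO2 (gas), −78 °C to rt; aq HCl
Reagents that add atoms: carbon dioxide, O=C=O; n-butyllithium, [Li]CCCC (supplies only the lithium of intermediate 8)
Why: Deprotonation of the terminal alkyne and carboxylation of the lithium acetylide with CO2 is a routine preparation of arylpropiolic acids.

**Step 4**
Reactants: 6 4-(benzyloxy)-2-bromo-6-(trimethylsilyl)phenyl trifluoromethanesulfonate; 9 3-(3,4-dimethoxyphenyl)prop-2-ynoic acid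
Product: 12 7-(benzyloxy)-5-bromo-2-(3,4-dimethoxyphenyl)-4H-chromen-4-one, via 5-(benzyloxy)-3-bromobenzyne 10 (not isolated), via ortho-hydroxyaryl ynone 11 (not isolated)
Conditions: 6 (1.5 equiv), CsF (4 equiv), THF, 125 °C, sealed tube
Reagents that add atoms: none
Why: Fluoride removes the silyl group of 6 and triflate departs to give aryne 10; the cesium carboxylate of 9 adds through oxygen to the aryne carbon remote from bromine, the aryl anion formed next to bromine attacks the ester carbonyl to give a four-membered alkoxide, and its ring opening gives the ortho-acyl phenoxide of 11 (new bonds C8a–O1 and C4a–C4). The phenoxide then adds to the β-carbon of the ynone in a 6-endo-dig oxa-Michael closure of ring C (new bond O1–C2), and protonation at C3 gives the chromone. The closest known reaction type is the fluoride-mediated insertion of arynes into the C–O bond of carboxylic acids, which with arylpropiolic acids is known to give flavones directly. No stereocentre is formed. The step needs regioselective addition to the unsymmetrical aryne: the bromine beside the triple bond distorts it so that the nucleophile attacks the distal carbon and the charge develops next to the inductively stabilising halogen, which should outweigh the weak opposite preference of the remote benzyloxy group, and intramolecular acyl transfer should outrun loss of bromide from the ortho-bromoaryl anion. 6-endo rather than 5-exo closure is expected because the phenoxide attacks the electrophilic β-carbon of the conjugated ynone under aprotic conditions.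

**Step 5**
Reactants: 12 7-(benzyloxy)-5-bromo-2-(3,4-dimethoxyphenyl)-4H-chromen-4-one
Product: 13 2-(3,4-dimethoxyphenyl)-7-hydroxy-4H-chromen-4-one
Conditions: H2 (1 atm), 10% Pd/C, NaOAc, EtOAc/MeOH, rt
Reagents that add atoms: none
Why: Catalytic hydrogenolysis should cleave the benzyl ether and hydrodehalogenate the aryl bromide in one operation, with acetate buffering the HBr, while the vinylogous-ester C2=C3 bond of the chromone is slow to reduce at one atmosphere.

**Step 6**
Reactants: 13 2-(3,4-dimethoxyphenyl)-7-hydroxy-4H-chromen-4-one; 14 prenyl bromide (1-bromo-3-methylbut-2-ene)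
Product: 15 2-(3,4-dimethoxyphenyl)-7-[(3-methylbut-2-en-1-yl)oxy]-4H-chromen-4-one
Conditions: K2CO3, acetone, reflux
Reagents that add atoms: none
Why: Williamson etherification, in which the acidic 7-hydroxyl (para to the C4 carbonyl) is O-alkylated by the primary allylic bromide in an SN2 reaction under mild carbonate conditions.

**Step 7**
Reactants: 15 2-(3,4-dimethoxyphenyl)-7-[(3-methylbut-2-en-1-yl)oxy]-4H-chromen-4-one
Product: 18 2-(3,4-dimethoxyphenyl)-3-hydroxy-7-[(3-methylbut-2-en-1-yl)oxy]-4H-chromen-4-one, via 3-lithioflavone 16 (not isolated), via dimethyl boronate 17 (not isolated)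
Conditions: LiN(iPr)2 (LDA, 1.3 equiv), THF, −78 °C; B(OMe)3, −78 to 0 °C; 30% aq H2O2, 0 °C to rt
Reagents that add atoms: hydrogen peroxide, OO (the C3 oxygen); trimethyl borate, COB(OC)OC (supplies only the boron and methoxy groups of intermediate 17); lithium diisopropylamide, [Li]N(C(C)C)C(C)C (supplies only the lithium of intermediate 16)
Why: Deprotonation of the flavone at C3 beside the lithium-binding C4 carbonyl, borylation and oxidative 1,2-shift from boron to oxygen is an established flavone-to-flavonol conversion, and LDA at −78 °C and basic peroxide should leave the prenyl ether and its isolated trisubstituted alkene untouched.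

**Compound list**
1 | 4-(benzyloxy)phenol | Oc1ccc(OCc2ccccc2)cc1 | starting material
2 | 4-(benzyloxy)-2,6-dibromophenol | Oc1c(Br)cc(OCc2ccccc2)cc1Br | intermediate
3 | [4-(benzyloxy)-2,6-dibromophenoxy]trimethylsilane | C[Si](C)(C)Oc1c(Br)cc(OCc2ccccc2)cc1Br | intermediate (not isolated)
4 | [5-(benzyloxy)-3-bromo-2-(trimethylsilyloxy)phenyl]lithium | C[Si](C)(C)Oc1c([Li])cc(OCc2ccccc2)cc1Br | intermediate (not isolated)
5 | lithium 4-(benzyloxy)-2-bromo-6-(trimethylsilyl)phenolate | [Li+].[O-]c1c(Br)cc(OCc2ccccc2)cc1[Si](C)(C)C | intermediate (not isolated)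
6 | 4-(benzyloxy)-2-bromo-6-(trimethylsilyl)phenyl trifluoromethanesulfonate | C[Si](C)(C)c1cc(OCc2ccccc2)cc(Br)c1OS(=O)(=O)C(F)(F)F | intermediate
7 | 4-ethynyl-1,2-dimethoxybenzene | C#Cc1ccc(OC)c(OC)c1 | starting material
8 | lithium (3,4-dimethoxyphenyl)acetylide | [Li]C#Cc1ccc(OC)c(OC)c1 | intermediate (not isolated)
9 | 3-(3,4-dimethoxyphenyl)prop-2-ynoic acid | OC(=O)C#Cc1ccc(OC)c(OC)c1 | intermediate
10 | 5-(benzyloxy)-3-bromobenzyne (5-(benzyloxy)-3-bromo-1,2-didehydrobenzene) | BrC1=CC(OCc2ccccc2)=CC#C1 | intermediate (not isolated)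
11 | 1-[4-(benzyloxy)-2-bromo-6-hydroxyphenyl]-3-(3,4-dimethoxyphenyl)prop-2-yn-1-one | COc1ccc(C#CC(=O)c2c(O)cc(OCc3ccccc3)cc2Br)cc1OC | intermediate (not isolated)
12 | 7-(benzyloxy)-5-bromo-2-(3,4-dimethoxyphenyl)-4H-chromen-4-one | COc1ccc(-c2cc(=O)c3c(Br)cc(OCc4ccccc4)cc3o2)cc1OC | intermediate
13 | 2-(3,4-dimethoxyphenyl)-7-hydroxy-4H-chromen-4-one | COc1ccc(-c2cc(=O)c3ccc(O)cc3o2)cc1OC | intermediate
14 | prenyl bromide (1-bromo-3-methylbut-2-ene) | CC(C)=CCBr | starting material
15 | 2-(3,4-dimethoxyphenyl)-7-[(3-methylbut-2-en-1-yl)oxy]-4H-chromen-4-one | COc1ccc(-c2cc(=O)c3ccc(OCC=C(C)C)cc3o2)cc1OC | intermediate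
16 | 3-lithio derivative of 15 | COc1ccc(-c2oc3cc(OCC=C(C)C)ccc3c(=O)c2[Li])cc1OC | intermediate (not isolated)
17 | dimethyl {2-(3,4-dimethoxyphenyl)-7-[(3-methylbut-2-en-1-yl)oxy]-4-oxo-4H-chromen-3-yl}boronate | COc1ccc(-c2oc3cc(OCC=C(C)C)ccc3c(=O)c2B(OC)OC)cc1OC | intermediate (not isolated)
18 | 2-(3,4-dimethoxyphenyl)-3-hydroxy-7-[(3-methylbut-2-en-1-yl)oxy]-4H-chromen-4-one (CNP0167607.0) | COc1ccc(-c2oc3cc(OCC=C(C)C)ccc3c(=O)c2O)cc1OC | target

**Step count**
Total: 7 steps. Longest linear sequence: 6 steps (1 → 2 → 6 → 12 → 13 → 15 → 18); step 3 is a one-step side branch.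

**Steps most likely to fail**

Step 4. The aryl anion formed after carboxylate addition may be protonated before it reaches the ester carbonyl, so that only O-arylation occurs. Addition to the aryne may also take the wrong orientation, or the propiolic acid may decarboxylate at 125 °C. The fallback closes ring C by a palladium-catalysed carbonylative Sonogashira annulation and sets out from alkyne 7. 3-(Benzyloxy)phenol would be iodinated (I2, NaHCO3, THF/H2O) ortho to the hydroxyl and para to the ether to give 5-(benzyloxy)-2-iodophenol F1. Coupling of F1 with 7 under CO (PdCl2(dppf) as source of zerovalent palladium, Et2NH, 120 °C) should give 7-(benzyloxy)-2-(3,4-dimethoxyphenyl)-4H-chromen-4-one F2. Hydrogenolysis of its benzyl ether (H2, Pd/C, EtOAc/MeOH) returns to the route at 13.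

Step 7. Metalation at C3 may be incomplete, or the amide base or the peroxide may attack the prenyl ether (allylic deprotonation, epoxidation of the alkene). The fallback installs the 3-hydroxyl by epoxidation and rearrangement before the prenyl group is present, and sets out from 13.
- Acetylation (Ac2O, pyridine) gives 2-(3,4-dimethoxyphenyl)-4-oxo-4H-chromen-7-yl acetate F3.
- Dimethyldioxirane in acetone/CH2Cl2 epoxidises the C2=C3 bond to the racemic, necessarily cis-fused 7-acetoxy-2-(3,4-dimethoxyphenyl)-2,3-epoxychroman-4-one F4.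
- Catalytic p-TsOH opens the epoxide at C2 and tautomerisation gives 2-(3,4-dimethoxyphenyl)-3-hydroxy-4-oxo-4H-chromen-7-yl acetate F5.
- Methanolysis (K2CO3, MeOH) gives 2-(3,4-dimethoxyphenyl)-3,7-dihydroxy-4H-chromen-4-one F6.
- One equivalent of prenyl bromide 14 with K2CO3 in acetone should alkylate the more acidic 7-hydroxyl in preference to the 3-hydroxyl, which is hydrogen-bonded to the C4 carbonyl. This returns to the route at 18.

Step 2. A second bromine–lithium exchange on the phenoxide, incomplete migration of silicon from oxygen to carbon, or sluggish triflation of the hindered lithium phenoxide may erode the one-pot sequence. The fallback replaces the silyl migration by external silylation of a protected aryllithium and sets out from 2.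
- Protection (MOMCl, iPr2NEt, CH2Cl2) gives 5-(benzyloxy)-1,3-dibromo-2-(methoxymethoxy)benzene F7.
- Mono bromine–lithium exchange (n-BuLi, THF, −78 °C) and a Me3SiCl quench give [5-(benzyloxy)-3-bromo-2-(methoxymethoxy)phenyl]trimethylsilane F8.
- Mild acetal cleavage (HCl, MeOH, rt) gives 4-(benzyloxy)-2-bromo-6-(trimethylsilyl)phenol F9.
- Triflation (Tf2O, pyridine, CH2Cl2, 0 °C) returns to the route at 6.

**Further compounds**
F1 | step 4 | 5-(benzyloxy)-2-iodophenol | Oc1cc(OCc2ccccc2)ccc1I
F2 | step 4 | 7-(benzyloxy)-2-(3,4-dimethoxyphenyl)-4H-chromen-4-one | COc1ccc(-c2cc(=O)c3ccc(OCc4ccccc4)cc3o2)cc1OC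
F3 | step 7 | 2-(3,4-dimethoxyphenyl)-4-oxo-4H-chromen-7-yl acetate | COc1ccc(-c2cc(=O)c3ccc(OC(C)=O)cc3o2)cc1OC
F4 | step 7 | rac-7-acetoxy-2-(3,4-dimethoxyphenyl)-2,3-epoxychroman-4-one (one enantiomer drawn) | COc1ccc([C@@]23O[C@@H]2C(=O)c2ccc(OC(C)=O)cc2O3)cc1OC
F5 | step 7 | 2-(3,4-dimethoxyphenyl)-3-hydroxy-4-oxo-4H-chromen-7-yl acetate | COc1ccc(-c2oc3cc(OC(C)=O)ccc3c(=O)c2O)cc1OC
F6 | step 7 | 2-(3,4-dimethoxyphenyl)-3,7-dihydroxy-4H-chromen-4-one | COc1ccc(-c2oc3cc(O)ccc3c(=O)c2O)cc1OC
F7 | step 2 | 5-(benzyloxy)-1,3-dibromo-2-(methoxymethoxy)benzene | COCOc1c(Br)cc(OCc2ccccc2)cc1Br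
F8 | step 2 | [5-(benzyloxy)-3-bromo-2-(methoxymethoxy)phenyl]trimethylsilane | COCOc1c(Br)cc(OCc2ccccc2)cc1[Si](C)(C)C
F9 | step 2 | 4-(benzyloxy)-2-bromo-6-(trimethylsilyl)phenol | Oc1c(Br)cc(OCc2ccccc2)cc1[Si](C)(C)C
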